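Rings A and C come from a cycloheptene-1,2-dione by a hemiketal-triggered ring contraction that expels C5.

1. Feature: C4 is a fully substituted carbinol carbon that bears the lactone carbonyl C5, C5 is esterified by the C9 oxygen (ring C: C4, C5, O, C9, C10), and C3 and C10 meet at C4 to close ring A. This is what a 1,2-dione leaves when C5, once a ring atom between C4 and C3, is pushed out of the ring.
2. Rings A and C are disconnected together to cycloheptene-1,2-dione 23 (ring C10–C4–C5–C3–C2–C1=C11, free C9 hydroxyl): hemiketal at C5, then 1,2-shift of C3 from C5 to C4.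
3. Dione 23 comes from cycloheptenone 19 by C5 hydroxylation and oxidation, 19 from ring-closing metathesis at C1=C11, and the C4–C5 bond from aldehyde 10 plus the β-lithio alkoxide of epoxide 14 (C3 from (R)-2-methylglycidol).
4. C9 and C10 come from a Sharpless epoxide of dienol 4 and a semipinacol 1,2-vinyl shift (C11 onto C10 with inversion).
5. Ring order: seven-membered carbocycle (step 11), rings A and C together (step 15), the C1/C11 diol while ring A is still flexible (step 17), ring B last by selenoetherification and selenoxide elimination (step 21).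

Key step: step 15

Remarks
- Atom labels follow the target: ring A = C1(OAc), C2, C3(Me,OH), C4, C10(Me), C11(OBz); C5 = lactone carbonyl on C4; ring B = C4–O–C6(Me2)–C7=C8–C9–C10; ring C = C4–C5–O–C9–C10. The target is 1S,3S,4S,9S,10R,11R in these labels.
- Assumption: both C4 epimers of carbinol 8 undergo the vinyl shift of step 5; C4 becomes a carbonyl there.
- Assumption: hydroxy dione 23 is drawn open, although it should rest largely as hemiketal 24.
- The C1/C11 diol is set on the bicyclic lactone before ring B is closed: once ring B exists, ring A is held in the half-chair with the C3 and C10 methyl groups both axial on the face that must be hydroxylated. The prenyl alkene is masked as its epoxide for that stretch (steps 16 to 20).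

Step 1
Reactants: 1 prop-2-yn-1-ol; 2 1-bromo-3-methylbut-2-ene (prenyl bromide)
Product: 4 (2E)-2,6-dimethylhepta-2,5-dien-1-ol, via alkenylalane 3 (not isolated)
Conditions: AlMe3 (3 equiv), Cp2ZrCl2 (25 mol%), CH2Cl2, 0 °C to rt; then 2, Pd(PPh3)4 (3 mol%), THF, rt; aq. HCl
Reagents that add atoms: trimethylaluminium, C[Al](C)C
Why: Negishi zirconium-catalysed syn-carboalumination puts methyl on the internal alkyne carbon and aluminium cis to it on the terminus, and palladium-catalysed coupling of the alkenylalane with the allylic bromide at its primary carbon goes with retention, so the 2E trisubstituted alkene (C9=C10) is fixed.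

Step 2
Reactants: 4 (2E)-2,6-dimethylhepta-2,5-dien-1-ol
Product: 5 [(2S,3S)-2-methyl-3-(3-methylbut-2-en-1-yl)oxiran-2-yl]methanol
Conditions: Ti(OiPr)4 (10 mol%), L-(+)-diethyl tartrate (12 mol%), t-BuOOH, 4 Å MS, CH2Cl2, −20 °C
Reagents that add atoms: tert-butyl hydroperoxide, CC(C)(C)OO
Why: Sharpless asymmetric epoxidation is confined to the allylic alcohol alkene (the prenyl alkene has no hydroxyl to bind titanium), and L-(+)-tartrate should deliver oxygen to the face that gives the 2S,3S epoxide, which sets C9 (S) and the face of C10.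

Step 3
Reactants: 5 epoxy alcohol
Product: 6 (2R,3S)-2-methyl-3-(3-methylbut-2-en-1-yl)oxirane-2-carbaldehyde
Conditions: TEMPO (10 mol%), PhI(OAc)2, CH2Cl2, rt
Reagents that add atoms: none
Why: oxoammonium oxidation (TEMPO with PhI(OAc)2) of the primary alcohol stops at the aldehyde and spares the epoxide and the alkene, and the α-carbon is quaternary so nothing can epimerise (the descriptor change at C2 is a priority change only).

Step 4
Reactants: 6 epoxy aldehyde; 7 vinylmagnesium bromide
Product: 8 1-[(2S,3S)-2-methyl-3-(3-methylbut-2-en-1-yl)oxiran-2-yl]prop-2-en-1-ol (both carbinol epimers)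
Conditions: CH2=CHMgBr, THF, −78 °C; aq. NH4Cl
Reagents that add atoms: none
Why: Grignard 1,2-addition to the aldehyde is much faster than epoxide opening at −78 °C, and the new carbinol centre (C4) may form as a mixture because it becomes a carbonyl in step 5.

Step 5
Reactants: 8 epoxy carbinol
Product: 10 (2S,3S)-2-ethenyl-2,6-dimethyl-3-(triethylsilyloxy)hept-5-enal, via silyl ether 9 (not isolated)
Conditions: Et3SiOTf (1.4 equiv), iPr2NEt, 4 Å MS, CH2Cl2, −78 to −40 °C
Reagents that add atoms: triethylsilyl trifluoromethanesulfonate, CC[Si](CC)(CC)OS(=O)(=O)C(F)(F)F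
Why: after O-silylation the excess silyl triflate opens the epoxide at the tertiary carbon C10 and the vinyl group shifts from C4 to C10 anti to the departing oxygen (semipinacol rearrangement of a 2,3-epoxy silyl ether, the non-aldol aldol manifold with alkenyl in place of hydride), so C10 forms with inversion as S, C9 keeps its oxygen and configuration as the triethylsilyl ether, and C4 becomes the aldehyde.

Step 6
Reactants: 11 (R)-2-methylglycidol
Product: 12 [(2S)-2-methyloxiran-2-yl]methyl 4-methylbenzenesulfonate
Conditions: TsCl, Et3N, DMAP (cat.), CH2Cl2, 0 °C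
Reagents that add atoms: 4-toluenesulfonyl chloride, Cc1ccc(cc1)S(Cl)(=O)=O
Why: sulfonylation of the primary alcohol leaves the stereocentre untouched (the change from R to S is a priority change only).

Step 7
Reactants: 12 glycidyl tosylate; 7 vinylmagnesium bromide
Product: 14 (2S)-2-methyl-2-(prop-2-en-1-yl)oxirane, via hydroxy tosylate alkoxide 13 (not isolated)
Conditions: CH2=CHMgBr, CuI (10 mol%), THF, −40 °C; then aq. NaOH, rt
Reagents that add atoms: none
Why: the copper-catalysed Grignard reagent opens the epoxide at its unsubstituted carbon and the tertiary alkoxide then displaces the neighbouring tosylate (epoxide transposition), so the C–O bond at the stereocentre is never broken and C3 is obtained as S.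

Step 8
Reactants: 14 (2S)-2-methyl-2-(prop-2-en-1-yl)oxirane; 10 aldehyde
Product: 16 7-ethenyl-4,7,11-trimethyl-8-(triethylsilyloxy)dodeca-1,10-diene-4,6-diol (C3 S and C9 S and C10 as in 10 with C4 carbinol epimers), via β-lithio alkoxide 15 (not isolated)
Conditions: lithium 4,4'-di-tert-butylbiphenylide (2.1 equiv), THF, −78 °C; then 10, −78 °C; aq. NH4Cl at −78 °C
Reagents that add atoms: none
Why: reductive lithiation cleaves the primary C–O bond of the epoxide to a β-lithio alkoxide, which cannot β-eliminate (the leaving group would be an oxide dianion) and adds as a primary organolithium to the non-enolisable aldehyde to form C4–C5, with the cold quench holding back silyl migration from the C9 oxygen.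

Step 9
Reactants: 16 diol
Product: 17 (4S,7S,8S)-7-ethenyl-4-hydroxy-4,7,11-trimethyl-8-(triethylsilyloxy)dodeca-1,10-dien-6-one
Conditions: Dess–Martin periodinane, NaHCO3, CH2Cl2, 0 °C to rt
Reagents that add atoms: none
Why: Dess–Martin oxidation takes the secondary C4 alcohol to the ketone, the tertiary C3 alcohol cannot be oxidised, and the buffered neutral medium avoids retro-aldol of the β-hydroxy ketone.

Step 10
Reactants: 17 hydroxy ketone
Product: 18 (4S,7S,8S)-4-(tert-butyldimethylsilyloxy)-7-ethenyl-4,7,11-trimethyl-8-(triethylsilyloxy)dodeca-1,10-dien-6-one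
Conditions: t-BuMe2SiOTf, 2,6-lutidine, CH2Cl2, −78 to 0 °C
Reagents that add atoms: tert-butyldimethylsilyl trifluoromethanesulfonate, CC(C)(C)[Si](C)(C)OS(=O)(=O)C(F)(F)F
Why: a silyl triflate with a hindered pyridine silylates the tertiary alcohol without enolising the ketone, and the tert-butyldimethylsilyl group is chosen so that the C9 triethylsilyl ether can be removed alone in step 14.

Step 11
Reactants: 18 bis-silyl ketone
Product: 19 (2S,6S)-6-(tert-butyldimethylsilyloxy)-2,6-dimethyl-2-[(1S)-4-methyl-1-(triethylsilyloxy)pent-3-en-1-yl]cyclohept-3-en-1-one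
Conditions: second-generation Grubbs catalyst (5 mol%), CH2Cl2 (2 mM), 40 °C
Reagents that add atoms: none
Why: ring-closing metathesis, in which the catalyst loads on the unhindered allyl terminus (C1) and closes onto the neopentyl vinyl group (C11) to the cycloheptene, whereas the competing cyclopentene (C11 with C7) would need initiation at the hindered vinyl group or at the trisubstituted alkene.

Step 12
Reactants: 19 cycloheptenone
Product: 21 C5-hydroxy derivative of 19 (α-hydroxy ketone with both C5 epimers), via lithium enolate 20 (not isolated)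
Conditions: LiN(SiMe3)2, THF, −78 °C; then 2-(phenylsulfonyl)-3-phenyloxaziridine, −78 °C; aq. NH4Cl
Reagents that add atoms: 2-(phenylsulfonyl)-3-phenyloxaziridine, O=S(=O)(c1ccccc1)N1OC1c1ccccc1
Why: C5 is the only enolisable position (C10 is quaternary) and the lithium enolate is hydroxylated by the Davis oxaziridine at a temperature that holds back β-elimination of the C3 silyloxy group, a route chosen because selenium dioxide would attack the prenyl group.

Step 13
Reactants: 21 α-hydroxy ketone
Product: 22 (3S,7S)-7-(tert-butyldimethylsilyloxy)-3,7-dimethyl-3-[(1S)-4-methyl-1-(triethylsilyloxy)pent-3-en-1-yl]cyclohept-4-ene-1,2-dione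
Conditions: Dess–Martin periodinane, NaHCO3, CH2Cl2, rt
Reagents that add atoms: none
Why: Dess–Martin oxidation of the α-hydroxy ketone gives the 1,2-dione without C–C cleavage, and the dione cannot enolise because C3 and C10 are quaternary.

Step 14
Reactants: 22 bis-silyl dione
Product: 23 (3S,7S)-7-(tert-butyldimethylsilyloxy)-3-[(1S)-1-hydroxy-4-methylpent-3-en-1-yl]-3,7-dimethylcyclohept-4-ene-1,2-dione
Conditions: HF·pyridine, pyridine, THF, 0 °C
Reagents that add atoms: none
Why: buffered fluoride cleaves the secondary triethylsilyl ether much faster than the tertiary tert-butyldimethylsilyl ether, freeing only the C9 hydroxyl.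

Step 15
Reactants: 23 hydroxy dione
Product: 25 hydroxy lactone (3S,4S,9S,10S; ring A cyclohexene cis-fused to ring C with C4–OH and C9 prenyl and C3–OSi(t-Bu)Me2), via bridged hemiketal 24 (not isolated)
Conditions: Sc(OTf)3 (10 mol%), 4 Å MS, CH2Cl2, rt to 40 °C
Reagents that add atoms: none
Why: Proposed new method: the free C9 hydroxyl adds to the C5 carbonyl (5-exo-trig; addition to C4 would need a four-membered ring) to give bridged hemiketal 24, a tertiary α-ketol whose C5–C3 bond lies over the π* orbital of the scandium-bound C4 carbonyl, and C3 shifts from C5 to C4 while C5 collapses to the lactone carbonyl. The closest known reaction types are the benzilic ester rearrangement of cyclic 1,2-diones with alkoxides and the Lewis acid-promoted α-ketol rearrangement; the hemiketal-triggered, Lewis acid-catalysed form on a cycloheptene-1,2-dione has no close example. Ring C closes by the 5-exo-trig hemiketalisation and is carried through, and ring A closes by ring contraction, the 1,2-shift of C3, which stays tied to C10 through C2, C1 and C11. C4 is the only new stereocentre and is set by the bicycle: C3 can reach C4 only on the face it occupies in 24, the face of C11, so ring A is cis-fused to ring C and the C4 hydroxyl ends on the face of the C10 methyl and of C8, as ring B needs. The step needs migration of C3 and no retro-aldol at C9–C10: C3 is the only carbon on C5 besides C4 and carries a donating silyloxy group, the dione is non-enolisable, and without base the C9 oxygen is held as the neutral hemiketal and not as an alkoxide. The change from a strained vicinal dione to an ester supplies the driving force.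

Step 16
Reactants: 25 hydroxy lactone
Product: 26 side-chain epoxide of 25 (C6–C7 oxirane with both C7 epimers)
Conditions: mCPBA (1.05 equiv), NaHCO3, CH2Cl2, −20 °C
Reagents that add atoms: 3-chloroperoxybenzoic acid, OOC(=O)c1cccc(Cl)c1
Why: Prilezhaev epoxidation picks the electron-rich trisubstituted alkene over the cis-disubstituted ring alkene next to quaternary C10, and the epoxide serves only as a mask so that osmium tetroxide meets the ring alkene alone in step 17.

Step 17
Reactants: 26 epoxy hydroxy lactone
Product: 27 C1,C11-diol of 26 (1S,11R; both hydroxyls cis to the C4 hydroxyl and the C10 methyl)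
Conditions: OsO4 (5 mol%), NMO, acetone/H2O, rt
Reagents that add atoms: osmium tetroxide, O=[Os](=O)(=O)=O; N-methylmorpholine N-oxide, C[N+]1([O-])CCOCC1; water, O
Why: Upjohn dihydroxylation should come from the convex face of the cis-fused bicycle, syn to the C4 hydroxyl and anti to ring C, the C9 branch and the C3 silyloxy group (through the half-chair with the C4 hydroxyl axial), which sets C1 and C11 cis to each other on the face of the C10 methyl.

Step 18
Reactants: 27 diol
Product: 28 C1 acetate of 27
Conditions: Ac2O, pyridine, CH2Cl2, 0 °C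
Reagents that add atoms: acetic anhydride, CC(=O)OC(C)=O
Why: acetylation goes to the less hindered C1 hydroxyl because the C11 hydroxyl is neopentyl (next to quaternary C10) and the tertiary C4 hydroxyl is inert.

Step 19
Reactants: 28 monoacetate
Product: 29 C1 acetate C11 benzoate (epoxide retained)
Conditions: BzCl, DMAP, pyridine, rt to 40 °C
Reagents that add atoms: benzoyl chloride, O=C(Cl)c1ccccc1
Why: DMAP-catalysed acylation benzoylates the remaining secondary hydroxyl at C11, while the tertiary α-hydroxy lactone hydroxyl at C4 does not react and the epoxide tolerates the basic medium.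

Step 20
Reactants: 29 epoxy diester
Product: 30 C1 acetate C11 benzoate with the prenyl alkene restored
Conditions: MeReO3 (10 mol%), PPh3, benzene, rt to 50 °C
Reagents that add atoms: none
Why: rhenium-catalysed oxygen-atom transfer from the epoxide to the phosphine returns the prenyl alkene under neutral conditions that spare the esters, the lactone and the silyl ether.

Step 21
Reactants: 30 hydroxy diester
Product: 33 C3 tert-butyldimethylsilyl ether of the target, via selenide 31 (not isolated), via selenoxide 32 (not isolated)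
Conditions: PhSeCl, pyridine, CH2Cl2, −78 °C; then 30% H2O2, 0 °C to rt
Reagents that add atoms: none
Why: phenylselenoetherification, in which the C4 hydroxyl (cis to C8 on ring C) opens the seleniranium ion at the tertiary carbon C6 (Markovnikov, 7-endo) to close ring B, followed by oxidation to the selenoxide and syn-elimination, which can only run towards C8 because C6 has no hydrogen, giving the C7=C8 alkene.

Step 22
Reactants: 33 silyl ether
Product: 34 target CNP0178319.3
Conditions: HF·pyridine, MeCN, rt
Reagents that add atoms: none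
Why: fluoride cleavage of the tertiary silyl ether under buffered acidic conditions leaves the acetate, the benzoate, the lactone and the allylic ether intact.

Compound list
1 | prop-2-yn-1-ol | C#CCO | starting material
2 | 1-bromo-3-methylbut-2-ene (prenyl bromide) | CC(C)=CCBr | starting material
3 | dimethylaluminium (2E)-3-(dimethylalumanyl)-2-methylprop-2-en-1-olate | C[Al](C)OC/C(C)=C/[Al](C)C | intermediate
4 | (2E)-2,6-dimethylhepta-2,5-dien-1-ol | OC/C(C)=C/CC=C(C)C | intermediate
5 | [(2S,3S)-2-methyl-3-(3-methylbut-2-en-1-yl)oxiran-2-yl]methanol | OC[C@]1(C)O[C@H]1CC=C(C)C | intermediate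
6 | (2R,3S)-2-methyl-3-(3-methylbut-2-en-1-yl)oxirane-2-carbaldehyde | O=C[C@]1(C)O[C@H]1CC=C(C)C | intermediate
7 | vinylmagnesium bromide | C=C[Mg]Br | starting material
8 | 1-[(2S,3S)-2-methyl-3-(3-methylbut-2-en-1-yl)oxiran-2-yl]prop-2-en-1-ol, both carbinol epimers | C=CC(O)[C@]1(C)O[C@H]1CC=C(C)C | intermediate
9 | triethylsilyl ether of 8 | C=CC(O[Si](CC)(CC)CC)[C@]1(C)O[C@H]1CC=C(C)C | intermediate
10 | (2S,3S)-2-ethenyl-2,6-dimethyl-3-(triethylsilyloxy)hept-5-enal (C9 S, C10 S) | O=C[C@@](C)(C=C)[C@@H](O[Si](CC)(CC)CC)CC=C(C)C | intermediate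
11 | (R)-2-methylglycidol, [(2R)-2-methyloxiran-2-yl]methanol | C[C@@]1(CO)CO1 | starting material
12 | [(2S)-2-methyloxiran-2-yl]methyl 4-methylbenzenesulfonate | C[C@@]1(COS(=O)(=O)c2ccc(C)cc2)CO1 | intermediate
13 | bromomagnesium alkoxide of (2S)-2-hydroxy-2-methylpent-4-en-1-yl 4-methylbenzenesulfonate | C=CC[C@](C)(O[Mg]Br)COS(=O)(=O)c1ccc(C)cc1 | intermediate
14 | (2S)-2-methyl-2-(prop-2-en-1-yl)oxirane | C=CC[C@@]1(C)CO1 | intermediate
15 | lithium (2R)-1-lithio-2-methylpent-4-en-2-olate | [Li]C[C@](C)(CC=C)O[Li] | intermediate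
16 | 7-ethenyl-4,7,11-trimethyl-8-(triethylsilyloxy)dodeca-1,10-diene-4,6-diol (4S,7R,8S; C6 epimers; C3 S, C9 S in target labels) | C=CC[C@](C)(O)CC(O)[C@@](C)(C=C)[C@@H](O[Si](CC)(CC)CC)CC=C(C)C | intermediate
17 | (4S,7S,8S)-7-ethenyl-4-hydroxy-4,7,11-trimethyl-8-(triethylsilyloxy)dodeca-1,10-dien-6-one | C=CC[C@](C)(O)CC(=O)[C@@](C)(C=C)[C@@H](O[Si](CC)(CC)CC)CC=C(C)C | intermediate
18 | (4S,7S,8S)-4-(tert-butyldimethylsilyloxy)-7-ethenyl-4,7,11-trimethyl-8-(triethylsilyloxy)dodeca-1,10-dien-6-one | C=CC[C@](C)(O[Si](C)(C)C(C)(C)C)CC(=O)[C@@](C)(C=C)[C@@H](O[Si](CC)(CC)CC)CC=C(C)C | intermediate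
19 | (2S,6S)-6-(tert-butyldimethylsilyloxy)-2,6-dimethyl-2-[(1S)-4-methyl-1-(triethylsilyloxy)pent-3-en-1-yl]cyclohept-3-en-1-one | O=C1C[C@@](C)(O[Si](C)(C)C(C)(C)C)CC=C[C@@]1(C)[C@@H](O[Si](CC)(CC)CC)CC=C(C)C | intermediate
20 | lithium enolate of 19 (C4=C5 enolate) | [Li]OC1=C[C@@](C)(O[Si](C)(C)C(C)(C)C)CC=C[C@@]1(C)[C@@H](O[Si](CC)(CC)CC)CC=C(C)C | intermediate
21 | C5-hydroxy derivative of 19 (α-hydroxy ketone, both C5 epimers; C3 S, C9 S, C10 S) | O=C1C(O)[C@@](C)(O[Si](C)(C)C(C)(C)C)CC=C[C@@]1(C)[C@@H](O[Si](CC)(CC)CC)CC=C(C)C | intermediate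
22 | (3S,7S)-7-(tert-butyldimethylsilyloxy)-3,7-dimethyl-3-[(1S)-4-methyl-1-(triethylsilyloxy)pent-3-en-1-yl]cyclohept-4-ene-1,2-dione | O=C1C(=O)[C@@](C)(O[Si](C)(C)C(C)(C)C)CC=C[C@@]1(C)[C@@H](O[Si](CC)(CC)CC)CC=C(C)C | intermediate
23 | (3S,7S)-7-(tert-butyldimethylsilyloxy)-3-[(1S)-1-hydroxy-4-methylpent-3-en-1-yl]-3,7-dimethylcyclohept-4-ene-1,2-dione (key-step precursor) | O=C1C(=O)[C@@](C)(O[Si](C)(C)C(C)(C)C)CC=C[C@@]1(C)[C@@H](O)CC=C(C)C | intermediate
24 | bridged hemiketal of 23 (C9–O–C5; C3 S, C5 S, C9 S, C10 S; C4 ketone as one-atom bridge) | O=C1[C@@]2(C)C=CC[C@](C)(O[Si](C)(C)C(C)(C)C)[C@]1(O)O[C@H]2CC=C(C)C | intermediate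
25 | (3S,3aS,7S,7aS)-7-(tert-butyldimethylsilyloxy)-7a-hydroxy-3a,7-dimethyl-3-(3-methylbut-2-en-1-yl)-3a,6,7,7a-tetrahydro-2-benzofuran-1(3H)-one (key-step product; 3S,4S,9S,10S in target labels) | O[C@@]12C(=O)O[C@@H](CC=C(C)C)[C@]1(C)C=CC[C@]2(C)O[Si](C)(C)C(C)(C)C | intermediate
26 | side-chain epoxide of 25 (3,3-dimethyloxiran-2-ylmethyl at C9; C7 epimers) | O[C@@]12C(=O)O[C@@H](CC3OC3(C)C)[C@]1(C)C=CC[C@]2(C)O[Si](C)(C)C(C)(C)C | intermediate
27 | C1,C11-diol of 26 (1S,3S,4S,9S,10S,11R; C1–OH, C11–OH, C4–OH and C10–Me on one face of ring A) | O[C@H]1C[C@](C)(O[Si](C)(C)C(C)(C)C)[C@]2(O)C(=O)O[C@@H](CC3OC3(C)C)[C@]2(C)[C@H]1O | intermediate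
28 | C1 acetate of 27 | CC(=O)O[C@H]1C[C@](C)(O[Si](C)(C)C(C)(C)C)[C@]2(O)C(=O)O[C@@H](CC3OC3(C)C)[C@]2(C)[C@H]1O | intermediate
29 | C1 acetate C11 benzoate, side-chain epoxide retained (1S,3S,4S,9S,10R,11R) | CC(=O)O[C@H]1C[C@](C)(O[Si](C)(C)C(C)(C)C)[C@]2(O)C(=O)O[C@@H](CC3OC3(C)C)[C@]2(C)[C@H]1OC(=O)c1ccccc1 | intermediate
30 | C1 acetate C11 benzoate with prenyl side chain and free C4–OH | CC(=O)O[C@H]1C[C@](C)(O[Si](C)(C)C(C)(C)C)[C@]2(O)C(=O)O[C@@H](CC=C(C)C)[C@]2(C)[C@H]1OC(=O)c1ccccc1 | intermediate
31 | ring B selenide (C4–O–C6 ether, C7–SePh, C7 epimers) | CC(=O)O[C@H]1C[C@](C)(O[Si](C)(C)C(C)(C)C)[C@]23OC(C)(C)C([Se]c4ccccc4)C[C@H](OC2=O)[C@]3(C)[C@H]1OC(=O)c1ccccc1 | intermediate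
32 | selenoxide of 31 | CC(=O)O[C@H]1C[C@](C)(O[Si](C)(C)C(C)(C)C)[C@]23OC(C)(C)C([Se](=O)c4ccccc4)C[C@H](OC2=O)[C@]3(C)[C@H]1OC(=O)c1ccccc1 | intermediate
33 | C3 tert-butyldimethylsilyl ether of the target | CC(=O)O[C@H]1C[C@](C)(O[Si](C)(C)C(C)(C)C)[C@]23OC(C)(C)C=C[C@H](OC2=O)[C@]3(C)[C@H]1OC(=O)c1ccccc1 | intermediate
34 | CNP0178319.3 (1S,3S,4S,9S,10R,11R) | CC(=O)O[C@H]1C[C@](C)(O)[C@]23OC(C)(C)C=C[C@H](OC2=O)[C@]3(C)[C@H]1OC(=O)c1ccccc1 | target

Total step count: 22. Longest linear sequence: 20 steps (steps 1 to 5, then 8 to 22; steps 6 and 7 make epoxide 14).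

Steps most likely to fail

Step 15 (proposed new method). The hemiketal may revert without rearranging, the C9–C10 bond may break by retro-aldol fragmentation, or the Lewis acid may add the new C4 hydroxyl across the prenyl alkene. The fallback sets out from dione 22, in which the C9 oxygen is still silylated and retro-aldol is closed off. Aqueous KOH in dioxane should bring about the classical benzilic acid ring contraction (addition of hydroxide to either carbonyl leads to the same constitution) and give ring-contracted hydroxy acid F1. HF·pyridine then frees the C9 hydroxyl to give hydroxy acid F2, and the C4 epimer with the carboxyl cis to C9 lactonises on treatment with CSA in toluene, rejoining the route at 25. C4 is then no longer set by the tether, so the other epimer would have to be separated.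

Step 21. Ring closure may be slow because ring A must fold so that the C1 acetoxy group comes between the axial C3 and C10 methyl groups; selenium may also be captured in the 6-exo sense or by the ring-free chloride. The fallback sets out from epoxy diester 29, before step 20. CSA in CH2Cl2 should open the protonated epoxide at the tertiary carbon C6 with the C4 hydroxyl (7-endo epoxide-opening etherification) to give ring B alcohol F3 with a C7 hydroxyl. Burgess reagent in benzene at 50 °C then dehydrates F3 by syn-elimination towards C8, rejoining the route at 33.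

Step 5. Hydride may migrate in place of vinyl, or the prenyl alkene may attack the silyl-activated aldehyde in a Prins-type cyclisation. The fallback sets out from epoxy aldehyde 6 and joins the fragments first. Addition of β-lithio alkoxide 15 gives epoxy diol F4, Dess–Martin oxidation gives epoxy hydroxy ketone F5, and t-BuMe2SiOTf with 2,6-lutidine gives silyl ether F6. CH2=CHMgBr with CeCl3 then gives tertiary carbinol F7, which is rearranged with Et3SiOTf. C4 now carries no hydrogen, vinyl should migrate in preference to the primary alkyl group, and the product is the less electrophilic ketone 18, where the route is rejoined (steps 8 to 10 are then not needed).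

Further compounds
F1 | step 15 | ring-contracted hydroxy acid, 1-hydroxycyclohex-3-ene-1-carboxylic acid with C3–OSi(t-Bu)Me2 and C9–OSiEt3 (desired C4 epimer) | OC(=O)[C@@]1(O)[C@@](C)(O[Si](C)(C)C(C)(C)C)CC=C[C@@]1(C)[C@@H](O[Si](CC)(CC)CC)CC=C(C)C
F2 | step 15 | hydroxy acid with free C9 hydroxyl | OC(=O)[C@@]1(O)[C@@](C)(O[Si](C)(C)C(C)(C)C)CC=C[C@@]1(C)[C@@H](O)CC=C(C)C
F3 | step 21 | ring B alcohol (C4–O–C6 ether, C7–OH, C7 epimers) | CC(=O)O[C@H]1C[C@](C)(O[Si](C)(C)C(C)(C)C)[C@]23OC(C)(C)C(O)C[C@H](OC2=O)[C@]3(C)[C@H]1OC(=O)c1ccccc1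
F4 | step 5 | epoxy diol from 6 and 15 (C4 epimers) | C=CC[C@](C)(O)CC(O)[C@]1(C)O[C@H]1CC=C(C)C
F5 | step 5 | epoxy hydroxy ketone | C=CC[C@](C)(O)CC(=O)[C@]1(C)O[C@H]1CC=C(C)C
F6 | step 5 | tert-butyldimethylsilyl ether of F5 | C=CC[C@](C)(O[Si](C)(C)C(C)(C)C)CC(=O)[C@]1(C)O[C@H]1CC=C(C)C
F7 | step 5 | tertiary vinyl carbinol (C4 epimers) | C=CC[C@](C)(O[Si](C)(C)C(C)(C)C)CC(O)(C=C)[C@]1(C)O[C@H]1CC=C(C)C
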